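Substrate is the limiting reagent, so I keep the books on it, in fractions of the charge.

- north-west: substrate 30 mM; run made earlier
- flask: substrate 20 mM; time 15 h

north-west run (percent of the substrate charged)

| time / min | side product / % | target / % |
|---|---|---|
| 8.00 | 0.2 | 4.0 |
| 15.0 | 1.1 | 10.9 |
| 25.0 | 0.5 | 18.4 |
| 50.0 | 0.9 | 34.6 |
| 90.0 | 4.5 | 36.0 |

(scatter of a reading: 1 percentage point)

- what was read earlier has a scatter of 1 percentage point, one standard deviation

- share of side product in side product plus target at 12 min
- share of side product in side product plus target at 15 h

I assume first-order steps, so that fractions do not shift with the charge and the north-west run can stand for the flask. Its ledger at 90.0 min has two entries: target 36.0 % and side product 4.5 %. By these readings, that leaves 59.5 % of the charge in neither column. I call this the unread gap: the fraction of the charge that is neither target nor side product.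

Target gained just 1.4 percentage points over the last interval, so I hold it at its reading. I book the gap to side product, and the closing entry is 64.0 % side product. With target and side product then summing to the whole charge, this is also my share at 15 h. At 12 min I commit to a small share and no more, since side product still read 0.9 % at 50.0 min, with a scatter of 1 point.

The forecast gives 2 % and 70 %, the second above my closing share, and it warns that “the rise rests on one noisy point”.

The flask gives 0.661 % and 60.2 %.

    substrate → intermediate A (k = 2.18 × 10⁻⁴ s⁻¹)
    substrate → intermediate B (k = 4.10 × 10⁻⁴ s⁻¹)
    intermediate A → intermediate C (k = 0.00176 s⁻¹)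
    intermediate B → target (k = 9.67 × 10⁻⁴ s⁻¹)
    intermediate C → intermediate D (k = 1.40 × 10⁻⁴ s⁻¹)
    intermediate D → side product (k = 1.13 × 10⁻⁴ s⁻¹)
    intermediate A → intermediate D (k = 4.31 × 10⁻⁴ s⁻¹)
    target ⇌ isomer of the product (K = 1.87, k = 1.88 × 10⁻⁴ s⁻¹)
    substrate → decomposition product (k = 2.43 × 10⁻⁷ s⁻¹)

At 1.50 h the flask has target 37.4 % and side product 4.27 %, a gap of 58.3 %, where the north-west readings gave 59.5 %. At 15.0 h the gap in the flask is 42.9 %, and nearly all of it is isomer of the product, 42.5 %, so my booking to side product fails. The half-life of target into isomer of the product, forward step alone, is 1.0 h, shorter than 15 h, and target in the flask stands at 22.8 % at 7.50 h and 22.7 % at 15.0 h.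

For the neighbour flask with 34 mM of substrate, the same books carry the gap 59.5 % and a closing share of 64.0 %. Computed, that flask gives 60.2 %, with 42.5 % as isomer of the product.

The data come from a simulation with made-up constants; noise was put on by code.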